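The synthesis rests on disconnecting the bond between ring A carbon C1' and the ketone carbon, and on using the neighbouring 2'-oxygen as a tether: the whole cinnamoyl unit is first hung on O2' as an aryl ester. The key step, an anionic Fries rearrangement triggered by iodine–lithium exchange, then moves the acyl group from O2' to C1' in one operation, forming the aryl–carbonyl bond and releasing the 2'-phenol. Its precursor is 5-(geranyloxy)-2-iodophenyl (E)-4-(silyloxy)cinnamate, in which the iodine, para to the geranyloxy group, fixes the site; it is assembled from 4-iodoresorcinol, geranyl bromide and p-coumaric acid.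

Key step: step 4

Remark: 4-iodoresorcinol, geranyl bromide and (E)-p-coumaric acid are taken as commercial; ring A is numbered with primes (C1' carries the ketone, C2' the hydroxyl, C4' the geranyloxy group).

Step 1
Reactants: 1 (E)-p-coumaric acid
Product: 3 (2E)-3-{4-[(tert-butyldimethylsilyl)oxy]phenyl}prop-2-enoic acid, via silyl ester 2 (not isolated)
Conditions: TBSCl (2.3 equiv), imidazole, DMF, rt; then AcOH/THF/H2O, rt
Reagents that add atoms: tert-butyldimethylsilyl chloride (TBSCl), CC(C)(C)[Si](C)(C)Cl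
Why: Imidazole-promoted silylation caps both the phenol and the acid, and the far more labile silyl ester alone is hydrolysed by aqueous acetic acid, which leaves the aryl silyl ether and the (E)-alkene intact (silyl protection with selective silyl ester hydrolysis).

Step 2
Reactants: 4 4-iodoresorcinol; 5 geranyl bromide
Product: 6 5-{[(2E)-3,7-dimethylocta-2,6-dien-1-yl]oxy}-2-iodophenol
Conditions: K2CO3 (1 equiv), acetone, rt
Reagents that add atoms: none
Why: Williamson ether synthesis, in which the unhindered hydroxyl para to iodine should be alkylated in preference to the hydroxyl shielded by the ortho iodine, by SN2 displacement at the primary allylic bromide with the (E)-alkene retained, while one equivalent of base and bromide limits dialkylation.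

Step 3
Reactants: 3 (2E)-3-{4-[(tert-butyldimethylsilyl)oxy]phenyl}prop-2-enoic acid; 6 5-{[(2E)-3,7-dimethylocta-2,6-dien-1-yl]oxy}-2-iodophenol
Product: 7 5-{[(2E)-3,7-dimethylocta-2,6-dien-1-yl]oxy}-2-iodophenyl (2E)-3-{4-[(tert-butyldimethylsilyl)oxy]phenyl}prop-2-enoate
Conditions: DCC, DMAP (cat.), CH2Cl2, 0 °C to rt
Reagents that add atoms: none
Why: Steglich esterification, in which DCC activates the acid as the O-acylisourea and DMAP relays the acyl group to the hindered ortho-iodophenol under neutral conditions that leave the silyl ether, the allylic ether and all alkenes untouched.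

Step 4
Reactants: 7 5-{[(2E)-3,7-dimethylocta-2,6-dien-1-yl]oxy}-2-iodophenyl (2E)-3-{4-[(tert-butyldimethylsilyl)oxy]phenyl}prop-2-enoate
Product: 10 (2E)-3-{4-[(tert-butyldimethylsilyl)oxy]phenyl}-1-(4-{[(2E)-3,7-dimethylocta-2,6-dien-1-yl]oxy}-2-hydroxyphenyl)prop-2-en-1-one, via aryllithium 8 (not isolated), via lithium phenoxide 9 (not isolated)
Conditions: n-BuLi (1.0 equiv), THF/Et2O, −100 °C to −78 °C; then AcOH
Reagents that add atoms: none
Why: Iodine–lithium exchange at the carbon para to the geranyloxy group should be far faster at −100 °C than addition of n-BuLi to the cinnamate, and the aryllithium 8 so formed attacks the ester carbonyl held on the neighbouring oxygen, the adduct collapsing with cleavage of the acyl–oxygen bond to the chelated lithium phenoxide 9 (1,3 O→C acyl shift). The closest known reaction type is the anionic Fries rearrangement of ortho-halophenyl esters set off by halogen–metal exchange. No ring is closed in the product and no stereocentre is formed; the (E)-enone and the geranyl (E)-alkene are carried through unchanged. The step needs site selectivity, secured because the carbanion can only arise at the iodine-bearing carbon (the acyl group cannot reach the position between the two oxygens or the one para to O2'), and chemoselectivity for carbonyl attack over conjugate addition, secured by the hard lithium centre and by the preferred ester rotamer, which places the carbonyl carbon and not the β-carbon next to the carbanion. The phenoxide formed deactivates the new ketone towards a second addition, and the allylic aryl ether and the silyl ether should be inert to the reagent at this temperature.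

Step 5
Reactants: 10 (2E)-3-{4-[(tert-butyldimethylsilyl)oxy]phenyl}-1-(4-{[(2E)-3,7-dimethylocta-2,6-dien-1-yl]oxy}-2-hydroxyphenyl)prop-2-en-1-one
Product: 11 (2E)-1-(4-{[(2E)-3,7-dimethylocta-2,6-dien-1-yl]oxy}-2-hydroxyphenyl)-3-(4-hydroxyphenyl)prop-2-en-1-one
Conditions: TBAF (1.1 equiv), AcOH (1.1 equiv), THF, 0 °C
Reagents that add atoms: none
Why: Fluoride-mediated cleavage of the aryl silyl ether, driven by the strength of the Si–F bond, with acetic acid buffering the phenoxides so that the 2'-hydroxychalcone should not close to the flavanone and the geranyl ether stays intact.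

Compound list
1 | (E)-p-coumaric acid, (2E)-3-(4-hydroxyphenyl)prop-2-enoic acid | O=C(O)/C=C/c1ccc(O)cc1 | starting material
2 | tert-butyldimethylsilyl (2E)-3-{4-[(tert-butyldimethylsilyl)oxy]phenyl}prop-2-enoate | CC(C)(C)[Si](C)(C)OC(=O)/C=C/c1ccc(O[Si](C)(C)C(C)(C)C)cc1 | intermediate
3 | (2E)-3-{4-[(tert-butyldimethylsilyl)oxy]phenyl}prop-2-enoic acid | CC(C)(C)[Si](C)(C)Oc1ccc(/C=C/C(=O)O)cc1 | intermediate
4 | 4-iodoresorcinol (4-iodobenzene-1,3-diol) | Oc1ccc(I)c(O)c1 | starting material
5 | geranyl bromide, (2E)-1-bromo-3,7-dimethylocta-2,6-diene | CC(C)=CCC/C(C)=C/CBr | starting material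
6 | 5-{[(2E)-3,7-dimethylocta-2,6-dien-1-yl]oxy}-2-iodophenol | CC(C)=CCC/C(C)=C/COc1ccc(I)c(O)c1 | intermediate
7 | 5-{[(2E)-3,7-dimethylocta-2,6-dien-1-yl]oxy}-2-iodophenyl (2E)-3-{4-[(tert-butyldimethylsilyl)oxy]phenyl}prop-2-enoate | CC(C)=CCC/C(C)=C/COc1ccc(I)c(OC(=O)/C=C/c2ccc(O[Si](C)(C)C(C)(C)C)cc2)c1 | intermediate
8 | aryllithium formed from 7 by iodine–lithium exchange (lithium in place of iodine) | CC(C)=CCC/C(C)=C/COc1ccc([Li])c(OC(=O)/C=C/c2ccc(O[Si](C)(C)C(C)(C)C)cc2)c1 | intermediate
9 | lithium phenoxide of 10 | CC(C)=CCC/C(C)=C/COc1ccc(C(=O)/C=C/c2ccc(O[Si](C)(C)C(C)(C)C)cc2)c(O[Li])c1 | intermediate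
10 | (2E)-3-{4-[(tert-butyldimethylsilyl)oxy]phenyl}-1-(4-{[(2E)-3,7-dimethylocta-2,6-dien-1-yl]oxy}-2-hydroxyphenyl)prop-2-en-1-one | CC(C)=CCC/C(C)=C/COc1ccc(C(=O)/C=C/c2ccc(O[Si](C)(C)C(C)(C)C)cc2)c(O)c1 | intermediate
11 | (2E)-1-(4-{[(2E)-3,7-dimethylocta-2,6-dien-1-yl]oxy}-2-hydroxyphenyl)-3-(4-hydroxyphenyl)prop-2-en-1-one (4'-O-geranylisoliquiritigenin) | CC(C)=CCC/C(C)=C/COc1ccc(C(=O)/C=C/c2ccc(O)cc2)c(O)c1 | target

Total step count: 5. Longest linear sequence: 4 steps (step 2, or step 1, then steps 3, 4 and 5).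

Steps most likely to fail

Step 4. The butyllithium or the aryllithium may add to the cinnamate (at the carbonyl or at the β-carbon), or the carbanion may close onto the β-carbon to a dihydrocoumarin, instead of clean acyl migration. The fallback sets out from compounds 6 and 3 and comes back to the route at compound 11. Phenol 6 would be silylated (TBSCl, imidazole, DMF) to tert-butyl(5-{[(2E)-3,7-dimethylocta-2,6-dien-1-yl]oxy}-2-iodophenoxy)dimethylsilane F1. Acid 3 would be converted (MeNHOMe·HCl, EDC·HCl, Et3N, CH2Cl2) into the Weinreb amide (2E)-3-{4-[(tert-butyldimethylsilyl)oxy]phenyl}-N-methoxy-N-methylprop-2-enamide F2. Iodine–magnesium exchange on F1 with i-PrMgCl·LiCl (THF, −20 °C) should give the arylmagnesium chloride F3, which is slow to undergo silyl migration. F3 should add to F2 at the amide carbonyl, forming the same aryl–carbonyl bond, and after aqueous NH4Cl give the bis-silyl chalcone (2E)-1-(2-[(tert-butyldimethylsilyl)oxy]-4-{[(2E)-3,7-dimethylocta-2,6-dien-1-yl]oxy}phenyl)-3-{4-[(tert-butyldimethylsilyl)oxy]phenyl}prop-2-en-1-one F4. Both silyl ethers would then be removed with two equivalents of buffered TBAF as in step 5 to give 11.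

Step 2. Alkylation may be unselective between the two hydroxyls, with dialkylation and C-alkylation alongside. The fallback sets out from compound 5 and comes back at compound 6; it sets the ether first and the iodine second. Excess resorcinol would be alkylated with 5 (K2CO3, acetone) to 3-{[(2E)-3,7-dimethylocta-2,6-dien-1-yl]oxy}phenol F5. Iodination of its phenoxide (I2, NaHCO3, THF/H2O, 0 °C) should occur ortho to the hydroxyl and para to the ether oxygen, as is usual for 3-alkoxyphenols, and should be much faster than attack of iodine on the trisubstituted alkenes.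

Step 5. Basic fluoride may close the 2'-hydroxychalcone to the flavanone, or buffered fluoride may cleave the silyl ether incompletely. The fallback sets out from compound 6 and comes back at compound 11; it replaces the silyl ether by an acetal that is removed with mild acid. Commercial 4-(oxan-2-yloxy)benzaldehyde and malonic acid (pyridine, piperidine, 90 °C, Knoevenagel–Doebner condensation) should give (2E)-3-[4-(oxan-2-yloxy)phenyl]prop-2-enoic acid F6. Esterification with 6 as in step 3 would give 5-{[(2E)-3,7-dimethylocta-2,6-dien-1-yl]oxy}-2-iodophenyl (2E)-3-[4-(oxan-2-yloxy)phenyl]prop-2-enoate F7. Treatment as in step 4 should lead through the aryllithium F8 and the lithium phenoxide F9 to (2E)-1-(4-{[(2E)-3,7-dimethylocta-2,6-dien-1-yl]oxy}-2-hydroxyphenyl)-3-[4-(oxan-2-yloxy)phenyl]prop-2-en-1-one F10. Acetal exchange (PPTS, EtOH, 50 °C) should then release 11 without touching the geranyl ether.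

Further compounds
F1 | step 4 | tert-butyl(5-{[(2E)-3,7-dimethylocta-2,6-dien-1-yl]oxy}-2-iodophenoxy)dimethylsilane | CC(C)=CCC/C(C)=C/COc1ccc(I)c(O[Si](C)(C)C(C)(C)C)c1
F2 | step 4 | (2E)-3-{4-[(tert-butyldimethylsilyl)oxy]phenyl}-N-methoxy-N-methylprop-2-enamide | CON(C)C(=O)/C=C/c1ccc(O[Si](C)(C)C(C)(C)C)cc1
F3 | step 4 | (2-[(tert-butyldimethylsilyl)oxy]-4-{[(2E)-3,7-dimethylocta-2,6-dien-1-yl]oxy}phenyl)magnesium chloride | CC(C)=CCC/C(C)=C/COc1ccc([Mg]Cl)c(O[Si](C)(C)C(C)(C)C)c1
F4 | step 4 | (2E)-1-(2-[(tert-butyldimethylsilyl)oxy]-4-{[(2E)-3,7-dimethylocta-2,6-dien-1-yl]oxy}phenyl)-3-{4-[(tert-butyldimethylsilyl)oxy]phenyl}prop-2-en-1-one | CC(C)=CCC/C(C)=C/COc1ccc(C(=O)/C=C/c2ccc(O[Si](C)(C)C(C)(C)C)cc2)c(O[Si](C)(C)C(C)(C)C)c1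
F5 | step 2 | 3-{[(2E)-3,7-dimethylocta-2,6-dien-1-yl]oxy}phenol | CC(C)=CCC/C(C)=C/COc1cccc(O)c1
F6 | step 5 | (2E)-3-[4-(oxan-2-yloxy)phenyl]prop-2-enoic acid | O=C(O)/C=C/c1ccc(OC2CCCCO2)cc1
F7 | step 5 | 5-{[(2E)-3,7-dimethylocta-2,6-dien-1-yl]oxy}-2-iodophenyl (2E)-3-[4-(oxan-2-yloxy)phenyl]prop-2-enoate | CC(C)=CCC/C(C)=C/COc1ccc(I)c(OC(=O)/C=C/c2ccc(OC3CCCCO3)cc2)c1
F8 | step 5 | aryllithium formed from F7 by iodine–lithium exchange | CC(C)=CCC/C(C)=C/COc1ccc([Li])c(OC(=O)/C=C/c2ccc(OC3CCCCO3)cc2)c1
F9 | step 5 | lithium phenoxide of F10 | CC(C)=CCC/C(C)=C/COc1ccc(C(=O)/C=C/c2ccc(OC3CCCCO3)cc2)c(O[Li])c1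
F10 | step 5 | (2E)-1-(4-{[(2E)-3,7-dimethylocta-2,6-dien-1-yl]oxy}-2-hydroxyphenyl)-3-[4-(oxan-2-yloxy)phenyl]prop-2-en-1-one | CC(C)=CCC/C(C)=C/COc1ccc(C(=O)/C=C/c2ccc(OC3CCCCO3)cc2)c(O)c1
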